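Begin with time. The run lasts 4.0 min, so compare that with one other time.

all flasks: pre-initiator 5 mol%
- south-east: free monomer 0.015 M; run made earlier
- north: free monomer 0.031 M; run made earlier
- Sunday's: free monomer 0.050 M; time 4.0 min
- Friday's: free monomer 0.025 M; time 4.0 min

| run | time / min | monomer in chains / % | free monomer / % |
|---|---|---|---|
| south-east | 0.333 | 0 | 100.2 |
| south-east | 0.500 | 0.6 | 100.1 |
| south-east | 0.833 | 1.1 | 98.3 |
| south-east | 1.33 | 4.4 | 96.4 |
| south-east | 2.50 | 11.9 | 88.2 |
| south-east | 4.00 | 27.3 | 73.3 |
| north | 0.250 | 0 | 99.4 |
| north | 0.833 | 2.2 | 96.5 |
| north | 1.33 | 7.9 | 92.6 |
| north | 2.00 | 17.7 | 83.0 |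
| north | 3.00 | 34.0 | 66.5 |
| north | 4.00 | 49.6 | 50.6 |

(scatter of a reading: 0.5 percentage points)

- the average divides the monomer in chains by the number of chains begun, living and dead together
- what was read earlier has a scatter of 0.5 percentage points, one standard deviation
- the earlier runs do not show the number of chains; that part of a forecast is a guess

* which of the two ends with the longer chains by the average number of monomer units in a chain (chains begun, living or dead) ("neither" if they lie within 10%) (Sunday's / Friday's / neither)
* average number of monomer units in a chain (chains begun, living or dead) at the end, Sunday's
* average number of monomer units in a chain (chains begun, living or dead) at the end, Friday's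

Take the logarithm of charge over free monomer left. In the north run it grows 3.66-fold from 2.00 min to 4.00 min, against 4.00 for a pure square of time. So treat it as a square. Divide run time by the root of that logarithm: this gives 4.85 min for north and 7.18 min for south-east. As read, the south-east square is 2.19 times the north one, and the north charge is 2.07 times the south-east one, so scale the square inversely with charge at this fixed loading. That gives 3.87 min for Sunday's: its growth time, the time at which that logarithm reaches one. Friday's gets 5.48 min.

Square the ratio of run time to growth time and take the exponential of its negative. On this estimate Sunday's keeps a fraction 0.344 of its free monomer, Friday's 0.587. The runs show no chain count, so assume that chains begun scale with charge at equal loading and time. Length then follows the fraction consumed, and my reckoning makes Sunday's chains 1.59 times Friday's, longer than the margin allows.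

The forecast says Sunday's, with 35 and 22 units, and adds: “The ratio of about 1.6 is firm”. The flask gives Sunday's, with 22.9 units against Friday's 14.5.

    free monomer + initiator → living end + monomer in chains (k = 2.40 M⁻¹ s⁻¹)
    free monomer + living end → monomer in chains + living end, rate k2*[living end]*[free monomer] (k = 5.40 M⁻¹ s⁻¹)
    pre-initiator → initiator (k = 0.00410 s⁻¹)

Set two half-lives side by side in Sunday's at 2.33 min: initiator has 0.15 min by its step with free monomer, pre-initiator 2.8 min by its conversion into initiator, so in Sunday's at that moment this conversion is the rate-limiting step of chain starting. At 4.00 min Sunday's holds 9.09 × 10⁻⁵ M initiator beside 0.00147 M living end. Its free monomer stands at 32.5%, against 34.4% from the growth time. Read at 1.50 min, the same recipe holds 83.5%, against 86.1% from the growth time.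

The readings were computed with made-up constants; scatter was added.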